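## Analysis of the target

The target 20 is methyl 7-hydroxy-5-[2-(4-hydroxyphenyl)ethyl]-2,2-dimethyl-8-(3-methylbut-2-enyl)-2H-chromene-6-carboxylate. It is a 2,2-dimethyl-2H-chromene whose benzene ring (ring A: C4a, C5, C6, C7, C8, C8a) is fully substituted. A two-carbon chain at C5 joins ring A to a 4-hydroxyphenyl ring (ring B). There is no stereocentre: C2 carries two methyl groups and the C3=C4 geometry is fixed by the pyran ring. The sensitive groups are the chromene double bond and the prenyl double bond (acid, electrophiles, hydrogenation), the prenyl group next to the C7 hydroxyl (acid-promoted closure to a chroman), two phenols, and the methyl ester that is hydrogen-bonded to the C7 hydroxyl. The difficulty is the order of six different substituents around ring A. Stepwise substitution of a resorcylate would have to tell C8 from C4a and would compete with O-alkylation. The strategy rests on three relations in ring A: the C6 ester is para to the C8a oxygen, the C7 oxygen is ortho to the ester, and C4a carries nothing of its own before the pyran is closed. This pattern maps onto a 2-pyrone-5-carboxylate (pyrone C5 becomes C6, C4 becomes C7, C3 becomes C8, C6 becomes C5). C8a and C4a are added as a two-carbon ketene acetal, and the lactone bridge is lost.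

## Retrosynthetic reasoning

**Pyran ring (20 to 17 and 18).** The bonds O1–C2 and C4–C4a are cut, which gives triphenol 17 and prenal 18. In 17 only C4a is unsubstituted and only the C8a hydroxyl is next to it, so condensation and oxa-6π closure can give one chromene only. The step is placed last so that the acid-sensitive chromene never meets deprotection conditions. The forward reaction needs a nucleophilic C4a, which is why the C7 hydroxyl (para to C4a) is freed beforehand.

**Protecting groups (17 to 16).** The two O–CH2 bonds of the methoxymethyl ethers at C7 and on ring B are cut. These acetals tolerate the bases, the heat and the silyl reagents used earlier and fall together under dilute acid. The C8a hydroxyl of 16 needs no protection because it is created free.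

**Ring A (16 to 10 and 12), the key disconnection.** The bonds C8–C8a and C5–C4a are cut. This leaves pyrone 10, which holds the prenyl group, the C7 oxygen, the ester and the arylethyl chain on four contiguous carbons in the correct order, and ketene acetal 12, which supplies only C8a with its oxygen and the bare C4a. Cuts elsewhere in ring A would require two heavily substituted partners to meet. Here the hindered partner is a stable heterocycle and the reactive partner is small. The forward reaction must form both bonds with the acetal carbon on pyrone C3, expel the lactone bridge (pyrone C2 and O1) and aromatise by loss of one silyloxy group with a C4a hydrogen. A bis(silyl) acetal is chosen so that the remaining oxygen substituent is a silyl ether that gives the free phenol on work-up.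

**Ketene acetal (12 to 11).** The O–Si bond is cut. Enolisation of silyl ester 11 and O-silylation give 12 in one step.

**Pyrone oxygen (10 to 9).** The O–CH2 bond at pyrone O4 is cut. The ether removes the acidic proton that would destroy 12 and fixes the 2-pyrone form of the ring.

**Lactone (9 to 8).** The O1–C2 bond of the pyrone is cut, which gives the open tricarbonyl diester 8. Only the ester on the prenylated arm can reach the side-chain ketone oxygen through a six-membered ring, so the ring closure has no regiochemical alternative.

**Side chain (8 to 6 and 3, through 7).** The bond between pyrone C5 and C6, that is, between the free methylene of 6 and the acyl carbon of 7, is cut. The prenyl group is already in 6, so acylation can only go to the unsubstituted methylene. This avoids a later C-alkylation of a 4-hydroxypyrone, where O-alkylation competes.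

**Prenyl group (6 to 4 and 5).** The bond from pyrone C3 to the allylic CH2 is cut. An acyclic β-keto ester enolate is alkylated at carbon by bromide 5.

**Ring B protection (3 to 1).** The O–CH2 bond is cut. The phenol of 1 has to be masked before the acid is activated.

## Alternatives that were turned down

**Alternative 1:** The pyran is the object of the key step. C3–C4 and O1–C2 are cut, which leads to the salicylaldehyde methyl 6-{2-[4-(tert-butyldimethylsilyloxy)phenyl]ethyl}-5-formyl-2,4-dihydroxy-3-(3-methylbut-2-enyl)benzoate A2 and (2-methylprop-1-enyl)boronic acid A3. In the forward direction a secondary amine condenses with the aldehyde of A2. The boron of A3 is held by the C8a phenoxide and delivers its alkenyl group to the iminium carbon (C4–C3). The amine then leaves and oxa-6π closure (O1–C2) gives A1, the ring B silyl ether of 20.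
- For it: the conditions are mild, the position of the formyl group fixes the pyran, and the closure does not depend on the nucleophilicity of ring A. On this point it is stronger than step 9 of the chosen route.
- Against it: the effort goes into the easiest ring. A2 still contains the hexasubstituted ring A, now with an extra formyl group that must be introduced next to an electrophile-sensitive prenyl group. A formylation and a silyl cleavage are added.
- Comparison: the chosen route closes the pyran from 17 in one step with all five carbons from 18 and spends its key step on the substitution pattern of ring A.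

**Alternative 2:** C4a–C5 and C6–C7 of ring A are cut. The partners are 1-methoxy-2-(3-methylbut-2-enyl)-1,3-bis(trimethylsilyloxy)buta-1,3-diene A5 and methyl 5-[4-(methoxymethoxy)phenyl]pent-2-ynoate A6. On heating, the CH2 terminus of A5 bonds to the β-carbon of A6 and the acetal terminus to the α-carbon. The adduct aromatises by expelling its methoxy group, and desilylation gives resorcylate A4, the ring B methoxymethyl ether of 17.
- For it: it is convergent, both ring A oxygens arrive unprotected, and it is probably two or three steps shorter than the chosen route. On step count it is the stronger plan.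
- Against it: an ynoate with an alkyl group on its β-carbon is a weak dienophile. The diene terminus that must bond to the ester-bearing carbon is fully substituted. Doubly silylated dienes of this kind are sensitive to heat and to hydrolysis, so decomposition or a conjugate addition without ring closure is the likely outcome.
- Comparison: in the chosen route the hindered partner is the robust pyrone 10, the small partner is the reactive one, and loss of the lactone bridge makes the sequence irreversible. The price is the extra steps to 10.

**Alternative 3:** Four bonds of ring A are cut: C4a–C5 (formed by a Wolff shift), C7–C8 and C8a–C4a (a [2+2] addition), and C6–C7 (a 6π closure). Irradiation of methyl (E)-3-(diazoacetyl)-5-[4-(triisopropylsilyloxy)phenyl]pent-2-enoate A8 gives vinylketene A10. A10 adds to the siloxyalkyne triisopropyl[(5-methylhex-4-en-1-ynyl)oxy]silane A9 to form a four-membered ring, which opens and recloses to A7. In A7 the C7 hydroxyl is free and the C8a oxygen is silylated.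
- For it: all six ring A substituents are placed with full regiocontrol under nearly neutral conditions. In regiochemical certainty of the ring-forming step it is at least equal to the chosen plan.
- Against it: A8 is an unsaturated diazoketone conjugated to an ester. It needs several steps with hazardous diazo chemistry and can cyclise onto its own double bond. A9 needs ynolate chemistry and is moisture-sensitive. The photochemical step is hard to scale. The oxygen differentiation is the reverse of what the pyran closure at C8a needs, so both silyl groups must be removed anyway.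
- Comparison: the chosen route reaches its diene by condensation chemistry from bulk materials and needs no photochemistry.

Key step: step 7

Remark on the chemistry: the target has no stereocentre. Compounds 6, 8 and 13 are racemic or tautomeric mixtures whose stereocentres disappear later, and the exocyclic double bond of 19 is not defined, so their SMILES carry no stereodescriptors.

## Route

Step 1
Reactants: 1 3-(4-hydroxyphenyl)propanoic acid
Product: 3 3-[4-(methoxymethoxy)phenyl]propanoic acid, via methoxymethyl ester 2 (not isolated)
Conditions: MOMCl (2.5 equiv), iPr2NEt (3 equiv), CH2Cl2, 0 °C → rt; then LiOH (3 equiv), THF/MeOH/H2O, rt; 1 M HCl to pH 4, 0 °C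
Reagents that add atoms: chloromethyl methyl ether, COCCl; lithium hydroxide, [Li+].[OH-] (its oxygen ends in the carboxyl group)
Why: O-alkylation of phenol and carboxylate gives the doubly protected compound 2; saponification then cleaves only the acyl–oxygen bond of the methoxymethyl ester, because the aryl acetal is stable to base.

Step 2
Reactants: 4 dimethyl 1,3-acetonedicarboxylate; 5 prenyl bromide
Product: 6 dimethyl 2-(3-methylbut-2-enyl)-3-oxopentanedioate
Conditions: 4 (2 equiv), NaH (1.05 equiv), THF, 0 °C; then 5 (1 equiv), 0 °C → rt
Reagents that add atoms: none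
Why: SN2 C-alkylation of the sodium enolate of a β-keto ester by an allylic bromide; the excess of the cheap diester 4 should limit a second alkylation, and the new stereocentre is of no consequence because it becomes sp2 in the pyrone.

Step 3
Reactants: 3 3-[4-(methoxymethoxy)phenyl]propanoic acid; 6 dimethyl 2-(3-methylbut-2-enyl)-3-oxopentanedioate
Product: 8 dimethyl 2-{3-[4-(methoxymethoxy)phenyl]propanoyl}-4-(3-methylbut-2-enyl)-3-oxopentanedioate, via acid chloride 7 (not isolated)
Conditions: 3, 1-chloro-N,N,2-trimethylprop-1-en-1-amine (1.1 equiv), CH2Cl2, 0 °C → rt; then added to 6, MgCl2 (1.1 equiv), pyridine (2.2 equiv), CH2Cl2, 0 °C → rt; aq. citric acid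
Reagents that add atoms: none
Why: The chloroenamine converts the acid into 7 without free HCl, which spares the aryl acetal; 7 then C-acylates the magnesium enolate of the β-keto ester (soft enolisation) at the unsubstituted CH2, which is less hindered and gives a product held as a stable magnesium chelate, whereas acylation at the prenylated carbon would give a quaternary centre that cannot enolise.

Step 4
Reactants: 8 dimethyl 2-{3-[4-(methoxymethoxy)phenyl]propanoyl}-4-(3-methylbut-2-enyl)-3-oxopentanedioate
Product: 9 methyl 4-hydroxy-6-{2-[4-(methoxymethoxy)phenyl]ethyl}-3-(3-methylbut-2-enyl)-2-oxo-2H-pyran-5-carboxylate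
Conditions: DBU (1.5 equiv), 4 Å molecular sieves, toluene, rt → 60 °C; cold 0.5 M HCl
Reagents that add atoms: none
Why: Base-mediated lactonisation of a 3,5-dioxo ester to a 4-hydroxy-2-pyrone: the enolate oxygen of the side-chain ketone attacks the ester of the prenylated arm, the only one that closes a six-membered ring, and methanol is lost; closure through carbon to a phloroglucinol would need a dianion and is not expected with an amidine base.

Step 5
Reactants: 9 methyl 4-hydroxy-6-{2-[4-(methoxymethoxy)phenyl]ethyl}-3-(3-methylbut-2-enyl)-2-oxo-2H-pyran-5-carboxylate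
Product: 10 methyl 4-(methoxymethoxy)-6-{2-[4-(methoxymethoxy)phenyl]ethyl}-3-(3-methylbut-2-enyl)-2-oxo-2H-pyran-5-carboxylate
Conditions: MOMCl (1.5 equiv), iPr2NEt (2 equiv), CH2Cl2, 0 °C
Reagents that add atoms: chloromethyl methyl ether, COCCl
Why: O-alkylation of the vinylogous acid by a hard electrophile with a hindered amine base should give the 4-alkoxy-2-pyrone; the ether removes the acidic proton that would destroy the ketene acetal in step 7 and fixes the diene in its 2-pyrone form.

Step 6
Reactants: 11 trimethylsilyl acetate
Product: 12 1,1-bis(trimethylsilyloxy)ethene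
Conditions: LiN(iPr)2 (1.05 equiv), THF, −78 °C; then Me3SiCl (1.1 equiv), −78 °C → rt; filtration under argon, distillation
Reagents that add atoms: chlorotrimethylsilane, C[Si](C)(C)Cl
Why: Deprotonation of the silyl ester and O-silylation of its lithium enolate is the standard preparation of ketene bis(silyl) acetals; low temperature and the hard silyl chloride favour silylation at oxygen over carbon.

Step 7
Reactants: 10 methyl 4-(methoxymethoxy)-6-{2-[4-(methoxymethoxy)phenyl]ethyl}-3-(3-methylbut-2-enyl)-2-oxo-2H-pyran-5-carboxylate; 12 1,1-bis(trimethylsilyloxy)ethene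
Product: 16 methyl 4-hydroxy-2-(methoxymethoxy)-6-{2-[4-(methoxymethoxy)phenyl]ethyl}-3-(3-methylbut-2-enyl)benzoate, via bicyclic lactone 13 (not isolated), via cyclohexadiene 14 (not isolated), via aryl trimethylsilyl ether 15 (not isolated)
Conditions: 12 (4 equiv), toluene, sealed tube, 110–130 °C; then K2CO3 (0.2 equiv), MeOH, 0 °C
Reagents that add atoms: none
Why: The electron-poor diene of 10 (pyrone C3 to C6) and the electron-rich alkene 12 should combine in an inverse-electron-demand [4+2] cycloaddition, probably asynchronous with the C6–CH2 bond leading, to the bridged lactone 13. Lactone 13 expels CO2 by retro-[4+2] to diene 14, which loses trimethylsilanol across the new CH2–C(OSiMe3)2 bond to give aryl silyl ether 15, and methanolysis frees the C8a phenol of 16; any 14 that survives is desilylated to the keto tautomer of 16, so both paths converge. The closest known reaction type is the addition of ketene acetals to 2-pyrone-5-carboxylates, which gives 4-alkoxybenzoates after loss of CO2 and an alcohol. Ring A is closed by this intermolecular [4+2] cycloaddition, which forms C8–C8a and C5–C4a from four pyrone carbons and the two acetal carbons, and is then aromatised by cycloreversion and elimination. No stereocentre remains, because the two bridgehead centres of 13 are destroyed on aromatisation. The step needs regiocontrol: pyrone C6 is β to the ester and δ to the lactone carbonyl and is therefore the electrophilic terminus, so the nucleophilic CH2 of 12 bonds there and the acetal carbon bonds to C3, whose electron density is raised by the C4 alkoxy group. This places the new oxygen para to the ester. The prenyl double bond and the two acetals should be inert, and heat is needed because both diene termini are fully substituted.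

Step 8
Reactants: 16 methyl 4-hydroxy-2-(methoxymethoxy)-6-{2-[4-(methoxymethoxy)phenyl]ethyl}-3-(3-methylbut-2-enyl)benzoate
Product: 17 methyl 2,4-dihydroxy-6-[2-(4-hydroxyphenyl)ethyl]-3-(3-methylbut-2-enyl)benzoate
Conditions: HCl (0.5 M in MeOH), 0 °C → rt
Reagents that add atoms: none
Why: Acid-catalysed transfer of both methoxymethyl groups to methanol (acetal exchange); dilute acid at room temperature is chosen so that neither phenol adds to the prenyl double bond, and the methyl ester cannot exchange in methanol.

Step 9
Reactants: 17 methyl 2,4-dihydroxy-6-[2-(4-hydroxyphenyl)ethyl]-3-(3-methylbut-2-enyl)benzoate; 18 3-methylbut-2-enal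
Product: 20 methyl 7-hydroxy-5-[2-(4-hydroxyphenyl)ethyl]-2,2-dimethyl-8-(3-methylbut-2-enyl)-2H-chromene-6-carboxylate, via ortho-quinone methide 19 (not isolated)
Conditions: 18 (3 equiv), ethylenediammonium diacetate (0.2 equiv), toluene, 110 °C
Reagents that add atoms: none
Why: Knoevenagel-type condensation of the iminium ion of prenal at C4a, the only unsubstituted carbon of ring A and activated by the ortho C8a and para C7 hydroxyls, gives 19 after loss of the amine, and 19 closes by oxa-6π electrocyclisation to the 2,2-dimethyl-2H-chromene; ring B is a simple phenol and should not react, and no stereocentre is formed.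

## Compound list

1 | 3-(4-hydroxyphenyl)propanoic acid | OC(=O)CCc1ccc(O)cc1 | starting material
2 | methoxymethyl 3-[4-(methoxymethoxy)phenyl]propanoate | COCOC(=O)CCc1ccc(OCOC)cc1 | intermediate (not isolated)
3 | 3-[4-(methoxymethoxy)phenyl]propanoic acid | OC(=O)CCc1ccc(OCOC)cc1 | intermediate
4 | dimethyl 1,3-acetonedicarboxylate | COC(=O)CC(=O)CC(=O)OC | starting material
5 | prenyl bromide (1-bromo-3-methylbut-2-ene) | CC(C)=CCBr | starting material
6 | dimethyl 2-(3-methylbut-2-enyl)-3-oxopentanedioate (racemic) | COC(=O)CC(=O)C(CC=C(C)C)C(=O)OC | intermediate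
7 | 3-[4-(methoxymethoxy)phenyl]propanoyl chloride | COCOc1ccc(CCC(=O)Cl)cc1 | intermediate (not isolated)
8 | dimethyl 2-{3-[4-(methoxymethoxy)phenyl]propanoyl}-4-(3-methylbut-2-enyl)-3-oxopentanedioate (mixture of stereoisomers and enol tautomers) | COC(=O)C(C(=O)CCc1ccc(OCOC)cc1)C(=O)C(CC=C(C)C)C(=O)OC | intermediate
9 | methyl 4-hydroxy-6-{2-[4-(methoxymethoxy)phenyl]ethyl}-3-(3-methylbut-2-enyl)-2-oxo-2H-pyran-5-carboxylate | O=C1OC(CCc2ccc(OCOC)cc2)=C(C(=O)OC)C(O)=C1CC=C(C)C | intermediate
10 | methyl 4-(methoxymethoxy)-6-{2-[4-(methoxymethoxy)phenyl]ethyl}-3-(3-methylbut-2-enyl)-2-oxo-2H-pyran-5-carboxylate | O=C1OC(CCc2ccc(OCOC)cc2)=C(C(=O)OC)C(OCOC)=C1CC=C(C)C | intermediate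
11 | trimethylsilyl acetate | CC(=O)O[Si](C)(C)C | starting material
12 | 1,1-bis(trimethylsilyloxy)ethene | C=C(O[Si](C)(C)C)O[Si](C)(C)C | intermediate
13 | methyl 5-(methoxymethoxy)-1-{2-[4-(methoxymethoxy)phenyl]ethyl}-4-(3-methylbut-2-enyl)-3-oxo-8,8-bis(trimethylsilyloxy)-2-oxabicyclo[2.2.2]oct-5-ene-6-carboxylate (racemic) | O=C1OC2(CCc3ccc(OCOC)cc3)CC(O[Si](C)(C)C)(O[Si](C)(C)C)C1(CC=C(C)C)C(OCOC)=C2C(=O)OC | intermediate (not isolated)
14 | methyl 6-(methoxymethoxy)-2-{2-[4-(methoxymethoxy)phenyl]ethyl}-5-(3-methylbut-2-enyl)-4,4-bis(trimethylsilyloxy)cyclohexa-1,5-diene-1-carboxylate | COC(=O)C1=C(CCc2ccc(OCOC)cc2)CC(O[Si](C)(C)C)(O[Si](C)(C)C)C(CC=C(C)C)=C1OCOC | intermediate (not isolated)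
15 | methyl 2-(methoxymethoxy)-6-{2-[4-(methoxymethoxy)phenyl]ethyl}-3-(3-methylbut-2-enyl)-4-(trimethylsilyloxy)benzoate | COC(=O)c1c(OCOC)c(CC=C(C)C)c(O[Si](C)(C)C)cc1CCc1ccc(OCOC)cc1 | intermediate (not isolated)
16 | methyl 4-hydroxy-2-(methoxymethoxy)-6-{2-[4-(methoxymethoxy)phenyl]ethyl}-3-(3-methylbut-2-enyl)benzoate | COC(=O)c1c(OCOC)c(CC=C(C)C)c(O)cc1CCc1ccc(OCOC)cc1 | intermediate
17 | methyl 2,4-dihydroxy-6-[2-(4-hydroxyphenyl)ethyl]-3-(3-methylbut-2-enyl)benzoate | COC(=O)c1c(O)c(CC=C(C)C)c(O)cc1CCc1ccc(O)cc1 | intermediate
18 | 3-methylbut-2-enal (prenal) | CC(C)=CC=O | starting material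
19 | methyl 6-hydroxy-2-[2-(4-hydroxyphenyl)ethyl]-5-(3-methylbut-2-enyl)-3-(3-methylbut-2-enylidene)-4-oxocyclohexa-1,5-diene-1-carboxylate (exocyclic geometry not defined) | COC(=O)C1=C(CCc2ccc(O)cc2)C(=CC=C(C)C)C(=O)C(CC=C(C)C)=C1O | intermediate (not isolated)
20 | methyl 7-hydroxy-5-[2-(4-hydroxyphenyl)ethyl]-2,2-dimethyl-8-(3-methylbut-2-enyl)-2H-chromene-6-carboxylate | COC(=O)c1c(O)c(CC=C(C)C)c2c(c1CCc1ccc(O)cc1)C=CC(C)(C)O2 | target

## Step count and weak points

Total step count: 9. Longest linear sequence: 7 steps (steps 1, 3, 4, 5, 7, 8, 9 from 1; equally steps 2, 3, 4, 5, 7, 8, 9 from 4).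

**Step 7 (key step).** The cycloaddition may be too slow, so that the ketene acetal is used up by silyl migration to carbon or by stray protonation before it adds. The cause would be that both diene termini are fully substituted and the C4 alkoxy group feeds electron density into the diene. The fallback changes the electronic design of the diene. It sets out from 9. Acetylation (Ac2O, pyridine, CH2Cl2, 0 °C) should give methyl 4-acetoxy-6-{2-[4-(methoxymethoxy)phenyl]ethyl}-3-(3-methylbut-2-enyl)-2-oxo-2H-pyran-5-carboxylate F1, whose acyloxy group is a much weaker donor. The same cycloaddition with 12, followed by methanolysis (K2CO3, MeOH) of both the aryl silyl ether and the aryl acetate, should give methyl 2,4-dihydroxy-6-{2-[4-(methoxymethoxy)phenyl]ethyl}-3-(3-methylbut-2-enyl)benzoate F2. Dilute HCl in MeOH removes the ring B acetal, and the route is rejoined at 17.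

**Step 5.** Alkylation may go to the lactone carbonyl oxygen and lead into the 4-pyranone series, or may stall at the hindered, hydrogen-bonded hydroxyl between the prenyl and ester groups. The fallback avoids an isolated ether. It sets out from 9. N,O-bis(trimethylsilyl)acetamide in toluene should give methyl 6-{2-[4-(methoxymethoxy)phenyl]ethyl}-3-(3-methylbut-2-enyl)-2-oxo-4-(trimethylsilyloxy)-2H-pyran-5-carboxylate F3 in the flask. The silyl group can move between the two oxygens, and only the 2-pyrone form is a diene. Addition of 12, heating as in step 7 and methanolysis should give methyl 2,4-dihydroxy-6-{2-[4-(methoxymethoxy)phenyl]ethyl}-3-(3-methylbut-2-enyl)benzoate F4. Dilute HCl in MeOH then leads back to 17.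

**Step 9.** Carbon–carbon bond formation at C4a, which is crowded by the C5 chain, may be slower than self-condensation of prenal. The fallback makes the C–O bond first and sets out from 16. O-Alkylation of the acidic C8a phenol with 3-chloro-3-methylbut-1-yne (K2CO3, KI, CuI cat., acetone, reflux) should give methyl 2-(methoxymethoxy)-6-{2-[4-(methoxymethoxy)phenyl]ethyl}-3-(3-methylbut-2-enyl)-4-[(2-methylbut-3-yn-2-yl)oxy]benzoate F5. Heating in xylene at 140 °C should bring about an aromatic propargyl Claisen rearrangement to the only free ortho carbon, a [1,5]-hydrogen shift and oxa-6π closure. The product would be methyl 7-(methoxymethoxy)-5-{2-[4-(methoxymethoxy)phenyl]ethyl}-2,2-dimethyl-8-(3-methylbut-2-enyl)-2H-chromene-6-carboxylate F6. Dilute HCl in MeOH then gives 20.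

**Step 8.** While the slower ring B acetal is being cleaved, a neighbouring phenol or methanol may add to the protonated prenyl double bond. The fallback changes the order of events and sets out from 16. The pyran is closed first through F5 and F6 as described for step 9, and the acetals are removed from F6. In F6 the C8a oxygen is already part of the pyran, and the C7 hydroxyl that is set free is tied to the ester by a hydrogen bond. This fallback accepts that the chromene is exposed to dilute acid, and it comes back at 20. No further compound arises (entry F0).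

## Further compounds

F1 | step 7 | methyl 4-acetoxy-6-{2-[4-(methoxymethoxy)phenyl]ethyl}-3-(3-methylbut-2-enyl)-2-oxo-2H-pyran-5-carboxylate | O=C1OC(CCc2ccc(OCOC)cc2)=C(C(=O)OC)C(OC(C)=O)=C1CC=C(C)C
F2 | step 7 | methyl 2,4-dihydroxy-6-{2-[4-(methoxymethoxy)phenyl]ethyl}-3-(3-methylbut-2-enyl)benzoate | COC(=O)c1c(O)c(CC=C(C)C)c(O)cc1CCc1ccc(OCOC)cc1
F3 | step 5 | methyl 6-{2-[4-(methoxymethoxy)phenyl]ethyl}-3-(3-methylbut-2-enyl)-2-oxo-4-(trimethylsilyloxy)-2H-pyran-5-carboxylate | O=C1OC(CCc2ccc(OCOC)cc2)=C(C(=O)OC)C(O[Si](C)(C)C)=C1CC=C(C)C
F4 | step 5 | methyl 2,4-dihydroxy-6-{2-[4-(methoxymethoxy)phenyl]ethyl}-3-(3-methylbut-2-enyl)benzoate | COC(=O)c1c(O)c(CC=C(C)C)c(O)cc1CCc1ccc(OCOC)cc1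
F5 | step 9 | methyl 2-(methoxymethoxy)-6-{2-[4-(methoxymethoxy)phenyl]ethyl}-3-(3-methylbut-2-enyl)-4-[(2-methylbut-3-yn-2-yl)oxy]benzoate | COC(=O)c1c(OCOC)c(CC=C(C)C)c(OC(C)(C)C#C)cc1CCc1ccc(OCOC)cc1
F6 | step 9 | methyl 7-(methoxymethoxy)-5-{2-[4-(methoxymethoxy)phenyl]ethyl}-2,2-dimethyl-8-(3-methylbut-2-enyl)-2H-chromene-6-carboxylate | COC(=O)c1c(OCOC)c(CC=C(C)C)c2c(c1CCc1ccc(OCOC)cc1)C=CC(C)(C)O2
F0 | step 8 | none | none
A1 | alternative 1 | methyl 5-{2-[4-(tert-butyldimethylsilyloxy)phenyl]ethyl}-7-hydroxy-2,2-dimethyl-8-(3-methylbut-2-enyl)-2H-chromene-6-carboxylate | COC(=O)c1c(O)c(CC=C(C)C)c2c(c1CCc1ccc(O[Si](C)(C)C(C)(C)C)cc1)C=CC(C)(C)O2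
A2 | alternative 1 | methyl 6-{2-[4-(tert-butyldimethylsilyloxy)phenyl]ethyl}-5-formyl-2,4-dihydroxy-3-(3-methylbut-2-enyl)benzoate | COC(=O)c1c(O)c(CC=C(C)C)c(O)c(C=O)c1CCc1ccc(O[Si](C)(C)C(C)(C)C)cc1
A3 | alternative 1 | (2-methylprop-1-enyl)boronic acid | CC(C)=CB(O)O
A4 | alternative 2 | methyl 2,4-dihydroxy-6-{2-[4-(methoxymethoxy)phenyl]ethyl}-3-(3-methylbut-2-enyl)benzoate | COC(=O)c1c(O)c(CC=C(C)C)c(O)cc1CCc1ccc(OCOC)cc1
A5 | alternative 2 | 1-methoxy-2-(3-methylbut-2-enyl)-1,3-bis(trimethylsilyloxy)buta-1,3-diene (C1=C2 geometry not defined) | COC(O[Si](C)(C)C)=C(CC=C(C)C)C(=C)O[Si](C)(C)C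
A6 | alternative 2 | methyl 5-[4-(methoxymethoxy)phenyl]pent-2-ynoate | COC(=O)C#CCCc1ccc(OCOC)cc1
A7 | alternative 3 | methyl 2-hydroxy-3-(3-methylbut-2-enyl)-4-(triisopropylsilyloxy)-6-{2-[4-(triisopropylsilyloxy)phenyl]ethyl}benzoate | COC(=O)c1c(O)c(CC=C(C)C)c(O[Si](C(C)C)(C(C)C)C(C)C)cc1CCc1ccc(O[Si](C(C)C)(C(C)C)C(C)C)cc1
A8 | alternative 3 | methyl (E)-3-(diazoacetyl)-5-[4-(triisopropylsilyloxy)phenyl]pent-2-enoate | [N-]=[N+]=CC(=O)/C(CCc1ccc(O[Si](C(C)C)(C(C)C)C(C)C)cc1)=C/C(=O)OC
A9 | alternative 3 | triisopropyl[(5-methylhex-4-en-1-ynyl)oxy]silane | CC(C)=CCC#CO[Si](C(C)C)(C(C)C)C(C)C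
A10 | alternative 3 | methyl (E)-3-(2-oxoethenyl)-5-[4-(triisopropylsilyloxy)phenyl]pent-2-enoate | O=C=C/C(CCc1ccc(O[Si](C(C)C)(C(C)C)C(C)C)cc1)=C/C(=O)OC
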